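Germacranolide numbering is used (ring C1–C10, lactone oxygen on C6, C7–C11(=C13)–C12). Everything rests on the O–C6 bond of the γ-lactone: the unit O–C6–C5=C4(CH3), an allylic C–O bond next to the ring-cis alkene of the ten-membered ring, is the hydro-acyloxylation product of a ring allene C4=C5=C6. The precursor is therefore a ten-membered 4,5-allenic acrylic acid, reached from a substituted cyclohexanone by an alkynyl oxy-Cope ring expansion that cleaves C4–C9. One gold-catalysed operation closes the lactone ring, converts the allene axis into the C6 stereocentre and sets the Z-alkene.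

Key step: step 16

Assumption: the hydroxyl epimer of step 2 and the face isomer of step 4 are taken to be separable by chromatography; TMS-EBX, (S)-Me-CBS, Burgess reagent and angelic acid are bought.

Step 1
Reactants: 1 2-methylcyclohexane-1,3-dione
Product: 2 2-ethynyl-2-methylcyclohexane-1,3-dione
Conditions: TMS-EBX (1.3 equiv), Bu4NF (1.3 equiv), THF, −78 °C to rt
Reagents that add atoms: TMS-EBX, 1-[(trimethylsilyl)ethynyl]-1,2-benziodoxol-3(1H)-one, C[Si](C)(C)C#CI1OC(=O)c2ccccc12
Why: Electrophilic ethynylation of the 1,3-diketone enolate by ethynylbenziodoxolone released in situ (known for stabilised enolates) attaches the carbons that become C5 and C6 to the future C4, which is quaternary but still prochiral.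

Step 2
Reactants: 2 2-ethynyl-2-methylcyclohexane-1,3-dione
Product: 3 (2R,3R)-2-ethynyl-3-hydroxy-2-methylcyclohexan-1-one
Conditions: (S)-2-methyl-CBS-oxazaborolidine (15 mol%), catecholborane (1.1 equiv), toluene, −78 to −40 °C
Reagents that add atoms: none
Why: Corey–Bakshi–Shibata desymmetrisation, in which the catalyst fixes the carbinol configuration (quaternary carbon as the large group) and hydride delivery anti to the pseudoaxial ethynyl group selects one enantiotopic carbonyl, so that the quaternary C4 centre is obtained as one enantiomer once the hydroxyl epimer (opposite C4 configuration) is removed by chromatography.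

Step 3
Reactants: 3 (2R,3R)-2-ethynyl-3-hydroxy-2-methylcyclohexan-1-one
Product: 4 (S)-2-ethynyl-2-methylcyclohex-3-en-1-one
Conditions: Burgess reagent (1.5 equiv), toluene, 70 °C
Reagents that add atoms: none
Why: Burgess dehydration (syn elimination of the sulfamate ester) can only proceed away from the quaternary carbon, which gives the C2=C3 alkene (target numbering) and leaves the C4 stereocentre untouched.

Step 4
Reactants: 4 (S)-2-ethynyl-2-methylcyclohex-3-en-1-one
Product: 5 (2R,3R,4S)-2-ethynyl-3,4-dihydroxy-2-methylcyclohexan-1-one (both hydroxyls cis to the methyl group)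
Conditions: OsO4 (2 mol%), NMO (1.3 equiv), acetone/H2O 4:1, 0 °C
Reagents that add atoms: N-methylmorpholine N-oxide, C[N+]1([O-])CCOCC1; water, O
Why: Upjohn syn-dihydroxylation, in which OsO4 should add anti to the ethynyl group that is pseudoaxial in the preferred half-chair and so place the C2 and C3 hydroxyls of the target cis to the methyl group, the face isomer being removed by chromatography.

Step 5
Reactants: 5 (2R,3R,4S)-2-ethynyl-3,4-dihydroxy-2-methylcyclohexan-1-one
Product: 6 (3aR,4R,7aS)-4-ethynyl-2,2,4-trimethylhexahydro-1,3-benzodioxol-5-one (acetonide of 5)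
Conditions: 2,2-dimethoxypropane, PPTS (cat.), CH2Cl2, rt
Reagents that add atoms: 2,2-dimethoxypropane, COC(C)(C)OC
Why: Acid-catalysed transketalisation closes the cis-fused dioxolane on the cis-diol, which masks both hydroxyls for the organometallic, basic and gold steps.

Step 6
Reactants: 6 acetonide ketone
Product: 8 (3aR,4R,6R,7aS)-4-ethynyl-2,2,4,6-tetramethylhexahydro-1,3-benzodioxol-5-one, via lithium enolate 7 (not isolated)
Conditions: LiN(i-Pr)2 (1.1 equiv), THF, −78 °C; MeI (1.2 equiv), −78 to 0 °C; then K2CO3, MeOH, rt
Reagents that add atoms: iodomethane, CI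
Why: Alkylation of the only possible enolate followed by base equilibration gives the thermodynamic C10 epimer with both methyl groups equatorial and cis, because the other epimer would need a syn-diaxial contact of the new methyl with the ethynyl group or, after ring flip, of the C4 methyl with the C2 oxygen.

Step 7
Reactants: 9 2-bromoprop-2-en-1-ol
Product: 10 [(2-bromoprop-2-en-1-yl)oxy](tert-butyl)dimethylsilane
Conditions: TBSCl, imidazole, CH2Cl2, 0 °C to rt
Reagents that add atoms: tert-butyldimethylsilyl chloride, CC(C)(C)[Si](C)(C)Cl
Why: Standard silylation protects the primary allylic alcohol, the future C12, for the organometallic steps.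

Step 8
Reactants: 10 [(2-bromoprop-2-en-1-yl)oxy](tert-butyl)dimethylsilane
Product: 11 tert-butyldimethyl{[2-methylidene-4-(trimethylsilyl)but-3-yn-1-yl]oxy}silane
Conditions: ethynyltrimethylsilane (1.3 equiv), PdCl2(PPh3)2 (3 mol%), CuI (6 mol%), Et3N, THF, 40 °C
Reagents that add atoms: ethynyltrimethylsilane, C#C[Si](C)(C)C
Why: Sonogashira coupling of the vinyl bromide with the terminal alkyne gives the cross-conjugated enyne that holds C8, C7, C11, C12 and C13.

Step 9
Reactants: 8 methylated acetonide ketone; 11 silyl enyne
Product: 13 tertiary propargylic alcohol (5S; new enynyl chain cis to the ring ethynyl group), via lithium acetylide 12 (not isolated)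
Conditions: 11 (2.2 equiv), MeLi (2.2 equiv), THF, 0 °C; CeCl3 (2.4 equiv), −78 °C; then 8, −78 to −40 °C; aq. NH4Cl
Reagents that add atoms: none
Why: Methyllithium cleaves the C–Si bond of the alkynylsilane and the derived organocerium acetylide adds to the hindered, enolisable ketone without enolisation (the excess offsets proton exchange with the ring C≡C–H), and equatorial attack on the face of the axial ethynyl group should prevail because the axial C3–O bond blocks the axial trajectory.

Step 10
Reactants: 13 tertiary propargylic alcohol
Product: 14 (E)-dienyl carbinol (5S; 1E-dienyl chain cis to the ring ethynyl group)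
Conditions: NaAlH2(OCH2CH2OMe)2 (Red-Al, 3.5 equiv), THF, 0 °C to rt; aq. potassium sodium tartrate
Reagents that add atoms: none
Why: Alkoxide-directed trans-hydroalumination of the propargylic alkyne (known for propargylic alcohols) gives the E-alkene, whereas the ring ethynyl group, deprotonated and only homopropargylic, is not reduced.

Step 11
Reactants: 14 (E)-dienyl carbinol
Product: 16 ten-membered (aS)-allenyl ketone (C9 ketone and C4=C5=C6 allene), via potassium enolate 15 (not isolated)
Conditions: KN(SiMe3)2 (1.05 equiv), 18-crown-6 (1.2 equiv), THF, −20 °C to rt; AcOH, −78 °C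
Reagents that add atoms: none
Why: Anionic oxy-Cope [3,3] shift of the 3-hydroxy-1-en-5-yne (acetylenic oxy-Cope) cleaves C4–C9 and forms C6–C7, which expands the six-membered to the ten-membered ring, while the suprafacial shift converts the C4 stereocentre into the allene axis and the chair-like array of the ground-state chair (ethynyl axial, E-dienyl equatorial) sets C7, before cold protonation of the enolate gives the ketone with the C10 configuration intact.

Step 12
Reactants: 16 ten-membered allenyl ketone
Product: 17 (9S)-alcohol (hydroxyl cis to the C10 methyl group)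
Conditions: LiBH(s-Bu)3 (L-Selectride, 1.3 equiv), THF, −78 °C; then aq. NaOH, H2O2, 0 °C
Reagents that add atoms: none
Why: Felkin–Anh addition of the bulky hydride (anti to the C10–C1 ring bond, past the C10 hydrogen) should give the C9 alcohol cis to the C10 methyl group, as bulky hydrides do with 2-methylcycloalkanones.

Step 13
Reactants: 17 (9S)-alcohol
Product: 18 C9 angelate
Conditions: angelic acid (3 equiv), 2,4,6-trichlorobenzoyl chloride (3 equiv), Et3N, toluene, rt; then 17, DMAP, toluene, 70 °C
Reagents that add atoms: angelic acid, C/C=C(/C)C(=O)O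
Why: Yamaguchi esterification through the mixed anhydride acylates the hindered secondary alcohol and is the usual way to introduce an angelate without isomerisation to the tiglate.

Step 14
Reactants: 18 C9 angelate
Product: 19 primary allylic alcohol (C12 carbinol)
Conditions: HF·pyridine, pyridine, THF, 0 °C to rt
Reagents that add atoms: none
Why: Buffered fluoride cleaves the primary silyl ether and leaves the acetonide, the allene and the Z-angelate untouched.

Step 15
Reactants: 19 primary allylic alcohol
Product: 21 allenic acrylic acid, via enal 20 (not isolated)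
Conditions: TEMPO (20 mol%), PhI(OAc)2 (2.5 equiv), MeCN/H2O 1:1, rt
Reagents that add atoms: water, O
Why: Oxoammonium (TEMPO) oxidation of the allylic alcohol to the enal and, through its hydrate, on to the acrylic acid proceeds in one flask under near-neutral conditions that spare the allene.

Step 16
Reactants: 21 allenic acrylic acid
Product: 22 2,3-O-isopropylidene derivative of the target (trans-fused lactone and 4Z alkene)
Conditions: Ph3PAuCl (5 mol%), AgOTf (5 mol%), CH2Cl2, 0 °C to rt
Reagents that add atoms: none
Why: The cationic monovalent gold complex binds the C5=C6 π bond of the allene on its exocyclic face (the face of the C4 methyl group), the carboxyl oxygen adds anti to gold at C6, and protodeauration of the C5 vinyl-gold species with retention releases the lactone. The closest known reaction type is the gold- or silver-catalysed cycloisomerisation of 4,5-allenoic acids to 5-alkenyl butyrolactones. The γ-lactone is closed in the 5-exo-trig mode on the proximal allene carbon. The new C6 stereocentre is controlled by the axial chirality of the ring allene (axis-to-centre transfer by anti addition), which itself stems from the quaternary C4 centre of 14, and with C7 already fixed this gives the trans-fused lactone. The step needs attack at C6 and not at C4, secured by the three-atom tether (5-exo against 7-endo), and the ring-cis C4=C5 geometry, secured because attack from the other face would place a trans trisubstituted alkene in the ten-membered ring. Competing nucleophiles are masked, since the C3 oxygen, which would otherwise close a 2,5-dihydrofuran, is held in the acetonide and the C9 oxygen is acylated.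

Step 17
Reactants: 22 lactone acetonide
Product: 23 CNP0229085.1 (target)
Conditions: AcOH/H2O 4:1, 40 °C
Reagents that add atoms: none
Why: Mild aqueous acid hydrolyses the acetonide without ionising the allylic lactone or isomerising the angelate, which releases the C2/C3 diol of the target.

Compound list

1 | 2-methylcyclohexane-1,3-dione | CC1C(=O)CCCC1=O | starting material
2 | 2-ethynyl-2-methylcyclohexane-1,3-dione | C#CC1(C)C(=O)CCCC1=O | intermediate
3 | (2R,3R)-2-ethynyl-3-hydroxy-2-methylcyclohexan-1-one (hydroxyl cis to ethynyl) | O=C1[C@](C)(C#C)[C@H](O)CCC1 | intermediate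
4 | (S)-2-ethynyl-2-methylcyclohex-3-en-1-one | O=C1[C@](C)(C#C)C=CCC1 | intermediate
5 | (2R,3R,4S)-2-ethynyl-3,4-dihydroxy-2-methylcyclohexan-1-one (both hydroxyls cis to the 2-methyl group) | O=C1[C@](C)(C#C)[C@@H](O)[C@@H](O)CC1 | intermediate
6 | (3aR,4R,7aS)-4-ethynyl-2,2,4-trimethylhexahydro-1,3-benzodioxol-5-one | O=C1[C@](C)(C#C)[C@H]2OC(C)(C)O[C@H]2CC1 | intermediate
7 | lithium enolate of 6 (enolate towards the ring CH2) | [Li]OC1[C@](C)(C#C)[C@H]2OC(C)(C)O[C@H]2CC=1 | intermediate
8 | (3aR,4R,6R,7aS)-4-ethynyl-2,2,4,6-tetramethylhexahydro-1,3-benzodioxol-5-one (both methyls cis to the ring oxygens, ethynyl trans) | O=C1[C@](C)(C#C)[C@H]2OC(C)(C)O[C@H]2C[C@H]1C | intermediate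
9 | 2-bromoprop-2-en-1-ol | C=C(Br)CO | starting material
10 | [(2-bromoprop-2-en-1-yl)oxy](tert-butyl)dimethylsilane | C=C(Br)CO[Si](C)(C)C(C)(C)C | intermediate
11 | tert-butyldimethyl{[2-methylidene-4-(trimethylsilyl)but-3-yn-1-yl]oxy}silane | C=C(CO[Si](C)(C)C(C)(C)C)C#C[Si](C)(C)C | intermediate
12 | lithium acetylide from 11 (C–Si replaced by C–Li) | [Li]C#CC(=C)CO[Si](C)(C)C(C)(C)C | intermediate
13 | (3aR,4R,5S,6R,7aS)-5-[3-({[tert-butyl(dimethyl)silyl]oxy}methyl)but-3-en-1-yn-1-yl]-4-ethynyl-2,2,4,6-tetramethylhexahydro-1,3-benzodioxol-5-ol (enynyl chain cis to ethynyl) | O[C@@]1(C#CC(=C)CO[Si](C)(C)C(C)(C)C)[C@](C)(C#C)[C@H]2OC(C)(C)O[C@H]2C[C@H]1C | intermediate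
14 | (3aR,4R,5S,6R,7aS)-5-[(1E)-3-({[tert-butyl(dimethyl)silyl]oxy}methyl)buta-1,3-dien-1-yl]-4-ethynyl-2,2,4,6-tetramethylhexahydro-1,3-benzodioxol-5-ol | O[C@@]1(/C=C/C(=C)CO[Si](C)(C)C(C)(C)C)[C@](C)(C#C)[C@H]2OC(C)(C)O[C@H]2C[C@H]1C | intermediate
15 | potassium enolate of 16 (C9–O, C8=C9, oxygen trans to C7) | [K+].[O-]/C1=C/[C@@H](C(=C)CO[Si](C)(C)C(C)(C)C)C=[C@@]=C(C)[C@H]2OC(C)(C)O[C@H]2C[C@H]1C | intermediate
16 | ten-membered allenyl ketone: C9 ketone, (aS)-allene C4=C5=C6, C7 bearing the 3-(silyloxy)prop-1-en-2-yl group, C2/C3 acetonide, C10 methyl | O=C1C[C@@H](C(=C)CO[Si](C)(C)C(C)(C)C)C=[C@@]=C(C)[C@H]2OC(C)(C)O[C@H]2C[C@H]1C | intermediate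
17 | (9S)-alcohol from 16 (hydroxyl cis to the C10 methyl group) | O[C@H]1C[C@@H](C(=C)CO[Si](C)(C)C(C)(C)C)C=[C@@]=C(C)[C@H]2OC(C)(C)O[C@H]2C[C@H]1C | intermediate
18 | C9 angelate [(Z)-2-methylbut-2-enoate] of 17 | C/C=C(/C)C(=O)O[C@H]1C[C@@H](C(=C)CO[Si](C)(C)C(C)(C)C)C=[C@@]=C(C)[C@H]2OC(C)(C)O[C@H]2C[C@H]1C | intermediate
19 | primary allylic alcohol from 18 (silyl ether cleaved) | C/C=C(/C)C(=O)O[C@H]1C[C@@H](C(=C)CO)C=[C@@]=C(C)[C@H]2OC(C)(C)O[C@H]2C[C@H]1C | intermediate
20 | enal (2-substituted acrolein) from 19 | C/C=C(/C)C(=O)O[C@H]1C[C@@H](C(=C)C=O)C=[C@@]=C(C)[C@H]2OC(C)(C)O[C@H]2C[C@H]1C | intermediate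
21 | allenic acid: 2-substituted acrylic acid on C7 of the ten-membered (aS)-allene | C/C=C(/C)C(=O)O[C@H]1C[C@@H](C(=C)C(=O)O)C=[C@@]=C(C)[C@H]2OC(C)(C)O[C@H]2C[C@H]1C | intermediate
22 | 2,3-O-isopropylidene derivative of the target (trans-fused lactone, 4Z alkene) | C=C1C(=O)O[C@@H]2/C=C(/C)[C@H]3OC(C)(C)O[C@H]3C[C@@H](C)[C@@H](OC(=O)/C(C)=C\C)C[C@@H]12 | intermediate
23 | CNP0229085.1 (2S,3R,4Z,6R,7S,9S,10R in the numbering used here) | C=C1C(=O)O[C@@H]2/C=C(/C)[C@@H](O)[C@@H](O)C[C@@H](C)[C@@H](OC(=O)/C(C)=C\C)C[C@@H]12 | target

Total step count: 17. Longest linear sequence: 15 steps (steps 1–6 and 9–17).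

Steps most likely to fail

Step 16 (key step). The gold-activated allene may be diverted: isomerisation to a 1,3-diene, addition on the face that leads to the ring-trans alkene, or slow protodeauration. The fallback sets out from 21 and uses an electrophile-induced closure of the same O–C6 bond. Iodolactonisation with N-iodosuccinimide (CH2Cl2, 0 °C), an anti addition of iodonium to C5 and carboxylate to C6, should give the 5-iodo lactone F1. Removal of the vinylic iodine with (Me3Si)3SiH and Et3B/air (toluene, −20 °C) would then return to the route at 22.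

Step 11. The potassium alkoxide may fragment instead of rearranging, the C≡C–H may be deprotonated, or C10 may epimerise in the basic medium. The fallback sets out from 14 and runs the shift on a neutral species. Silylation (Me3SiOTf, 2,6-lutidine, CH2Cl2, −78 °C) should give the trimethylsilyl ether F2. Thermal siloxy-Cope rearrangement (degassed 1,2-dichlorobenzene, 190 °C, sealed tube) would give the ring-expanded trimethylsilyl enol ether F3. Mild methanolysis (citric acid, MeOH, 0 °C) would return to the route at 16.

Step 4. Facial selectivity of the dihydroxylation may be poor, because only the modest preference of the ethynyl group for the pseudoaxial position separates the two faces. The fallback sets out from 4 and changes the order of events so that the ring is conformationally locked first. Methylation (LiN(i-Pr)2, MeI, THF, −78 °C; then K2CO3, MeOH) should give the cis-2,6-dimethyl enone F4, and its trans epimer can be recycled by re-equilibration. In F4 the half-chair with pseudoaxial ethynyl is the only accessible one, since the flipped form needs a methyl/methyl syn-diaxial contact. OsO4/NMO should then add from the methyl face only to give the diol F5. Acetonide formation (2,2-dimethoxypropane, PPTS) would return to the route at 8.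

Further compounds

F1 | step 16 | 5-iodo lactone (C5-iodo analogue of 22, iodine cis to the C4 methyl group) | C=C1C(=O)O[C@@H]2/C(I)=C(/C)[C@H]3OC(C)(C)O[C@H]3C[C@@H](C)[C@@H](OC(=O)/C(C)=C\C)C[C@@H]12
F2 | step 11 | trimethylsilyl ether of 14 | C[Si](C)(C)O[C@@]1(/C=C/C(=C)CO[Si](C)(C)C(C)(C)C)[C@](C)(C#C)[C@H]2OC(C)(C)O[C@H]2C[C@H]1C
F3 | step 11 | trimethylsilyl enol ether of 16 (C8=C9) | C[Si](C)(C)O/C1=C/[C@@H](C(=C)CO[Si](C)(C)C(C)(C)C)C=[C@@]=C(C)[C@H]2OC(C)(C)O[C@H]2C[C@H]1C
F4 | step 4 | (2S,6R)-2-ethynyl-2,6-dimethylcyclohex-3-en-1-one (methyl groups cis) | O=C1[C@](C)(C#C)C=CC[C@H]1C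
F5 | step 4 | (2R,3R,4S,6R)-2-ethynyl-3,4-dihydroxy-2,6-dimethylcyclohexan-1-one | O=C1[C@](C)(C#C)[C@@H](O)[C@@H](O)C[C@H]1C
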